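**Retrosynthetic overview**

- Numbering and feature: chain C1 (OCH2) to C9; ring C1' (stereocentre), C2' (C–CH3), C3' (=CH), C4', C5', C6' (C(CH3)2). The plan rests on the fact that the only stereocentre, C1', is bonded directly to the ring alkene carbon C2' and is flanked by the gem-dimethyl carbon C6'.
- Ester C–O bond: target 22 comes from arachidonic acid 21 and terpenol 20 (last step).
- Chain: C1 from formaldehyde and the C3 methyl by methylalumination of alkyne 17; C5–C6 by Negishi coupling of alkenyl iodide 13 with the C2–C5 zinc reagent 15; the C7 methyl by methylalumination of alkyne 11; C7–C8 by acetylide alkylation of iodide 10.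
- Ring (the only ring, closed in step 5): C1'–C2' is cut back to the acyclic (Z)-alkenyl iodide/(E)-enoate 7. An enantioselective reductive Heck cyclisation closes the cyclohexene, fixes C2'=C3' and creates (S)-C1' in one event.
- Precursor 7: four steps from 2,2-dimethylpent-4-enal 1 (olefination, hydroboration–oxidation, oxidation, (Z)-iodo-olefination).

Key step: step 5

Assumption: the sense of induction of BINAP in step 5 cannot be fixed in advance; (R)-BINAP is written, and its antipode is to be used if a pilot run shows the (1R)-ester.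

**Route**

Step 1
Reactants: 1 2,2-dimethylpent-4-enal; 2 triethyl phosphonoacetate
Product: 3 ethyl (2E)-4,4-dimethylhepta-2,6-dienoate
Conditions: NaH, THF, 0 °C to rt
Reagents that add atoms: none
Why: Horner–Wadsworth–Emmons olefination of a non-enolisable, α-quaternary aldehyde with the stabilised phosphonate anion should give the (E)-enoate.

Step 2
Reactants: 3 ethyl (2E)-4,4-dimethylhepta-2,6-dienoate
Product: 5 ethyl (2E)-7-hydroxy-4,4-dimethylhept-2-enoate, via B-alkyl-9-BBN adduct 4 (not isolated)
Conditions: 9-BBN, THF, 0 °C to rt; then NaBO3·4H2O, THF/H2O, rt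
Reagents that add atoms: 9-borabicyclo[3.3.1]nonane, [H]B1C2CCCC1CCC2 (boron and bicycle stay only in 4); sodium perborate tetrahydrate, [Na+].[Na+].O[B-]1(O)OO[B-](O)(O)OO1 (supplies the hydroxyl oxygen)
Why: Anti-Markovnikov hydroboration–oxidation; the bulky dialkylborane should add to the unhindered terminal alkene much faster than to the electron-poor enoate, and perborate oxidises the C–B bond without hydrolysing the ester.

Step 3
Reactants: 5 ethyl (2E)-7-hydroxy-4,4-dimethylhept-2-enoate
Product: 6 ethyl (2E)-4,4-dimethyl-7-oxohept-2-enoate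
Conditions: DMP, CH2Cl2, 0 °C to rt
Reagents that add atoms: none
Why: Dess–Martin oxidation converts the primary alcohol to the aldehyde under neutral conditions that leave the enoate untouched.

Step 4
Reactants: 6 ethyl (2E)-4,4-dimethyl-7-oxohept-2-enoate
Product: 7 ethyl (2E,7Z)-8-iodo-4,4-dimethylnona-2,7-dienoate
Conditions: EtPPh3I, n-BuLi, THF, rt; I2, −78 °C; NaN(SiMe3)2, −20 °C; then 6, −78 to −20 °C
Reagents that add atoms: ethyltriphenylphosphonium iodide, CC[P+](c1ccccc1)(c1ccccc1)c1ccccc1.[I-]; iodine, II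
Why: Wittig olefination with the α-iodo ylide (Stork–Zhao-type iodo-olefination) should give the (Z)-2-iodoalk-2-ene under kinetic control, and the enoate is spared because it has no γ-hydrogen and its β-carbon is neopentyl.

Step 5
Reactants: 7 ethyl (2E,7Z)-8-iodo-4,4-dimethylnona-2,7-dienoate
Product: 8 ethyl 2-[(1S)-2,6,6-trimethylcyclohex-2-en-1-yl]acetate
Conditions: Pd(OAc)2 (5 mol %), (R)-BINAP (7.5 mol %), HCO2Na (3 equiv), degassed EtOH, 70 °C
Reagents that add atoms: none
Why: Proposed new method: zerovalent palladium–BINAP inserts into the C8–I bond of 7 with retention of the (Z) geometry, iodide dissociates in the protic medium, and the cationic alkenylpalladium adds syn across the tethered (E)-enoate so that C8 bonds to the β-carbon C3 (ring bond C2'–C1'), after which the palladium enolate at C2 is reduced by formate (decarboxylation to a palladium hydride and C–H reductive elimination, or protonolysis of the O-bound enolate) to CH2. The closest known reaction type is the palladium–bisphosphine-catalysed enantioselective intramolecular reductive Heck cyclisation of aryl halides onto tethered enones with a hydride donor, together with racemic formate-mediated reductive Heck cyclisations of alkenyl iodides; the alkenyl iodide and the acyclic enoate in the asymmetric variant are the extension. The cyclohexene ring closes in the 6-exo-trig mode. The stereocentre C1' is set by the chiral bisphosphine on palladium, which must direct C–C bond formation to the Si face of C3 to give the (1S) product. Reduction of the palladium enolate must outrun β-hydride elimination of the C1' hydrogen, which the ester (O-bound enolate), the protic solvent and excess formate favour, and cyclisation must outrun direct reduction of the alkenylpalladium, which the gem-dimethyl group at C4 (Thorpe–Ingold effect) favours. The position of the ring alkene is fixed because the retained (Z)-alkenyl unit becomes C2'=C3'; no silver salt is used, since formate would reduce it.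

Step 6
Reactants: 8 ethyl 2-[(1S)-2,6,6-trimethylcyclohex-2-en-1-yl]acetate
Product: 9 2-[(1S)-2,6,6-trimethylcyclohex-2-en-1-yl]ethan-1-ol
Conditions: LiAlH4, Et2O, 0 °C
Reagents that add atoms: none
Why: Hydride reduction of the ester to the primary alcohol does not touch the trisubstituted alkene or the non-acidic allylic stereocentre.

Step 7
Reactants: 9 2-[(1S)-2,6,6-trimethylcyclohex-2-en-1-yl]ethan-1-ol
Product: 10 (6S)-6-(2-iodoethyl)-1,5,5-trimethylcyclohex-1-ene
Conditions: I2, PPh3, imidazole, CH2Cl2, 0 °C to rt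
Reagents that add atoms: iodine, II
Why: Appel-type iodination (Garegg–Samuelsson conditions) replaces the primary hydroxyl by iodide through the alkoxyphosphonium salt, two carbons away from the stereocentre.

Step 8
Reactants: 10 (6S)-6-(2-iodoethyl)-1,5,5-trimethylcyclohex-1-ene
Product: 11 (6S)-6-(but-3-yn-1-yl)-1,5,5-trimethylcyclohex-1-ene
Conditions: LiC≡CH·H2NCH2CH2NH2, DMSO, 10 °C to rt
Reagents that add atoms: lithium acetylide–ethylenediamine complex, [Li+].[C-]#C.NCCN
Why: SN2 alkylation of lithium acetylide by the unhindered primary iodide in a dipolar aprotic solvent forms the C7–C8 bond.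

Step 9
Reactants: 11 (6S)-6-(but-3-yn-1-yl)-1,5,5-trimethylcyclohex-1-ene
Product: 13 (6S)-6-[(3E)-4-iodo-3-methylbut-3-en-1-yl]-1,5,5-trimethylcyclohex-1-ene, via alkenyldimethylalane 12 (not isolated)
Conditions: Me3Al, Cp2ZrCl2 (0.25 equiv), CH2Cl2, 0 °C to rt; then I2, THF, −30 to 0 °C
Reagents that add atoms: trimethylaluminium, C[Al](C)C; iodine, II
Why: Negishi zirconium-catalysed carboalumination adds CH3 and Al syn across the terminal alkyne with Al at the terminus, and iodinolysis with retention gives the (E)-alkenyl iodide; the ring alkene is inert to the reagent.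

Step 10
Reactants: 13 (6S)-6-[(3E)-4-iodo-3-methylbut-3-en-1-yl]-1,5,5-trimethylcyclohex-1-ene; 14 (4-bromobut-1-yn-1-yl)trimethylsilane (commercial)
Product: 16 trimethyl{(5E)-6-methyl-8-[(1S)-2,6,6-trimethylcyclohex-2-en-1-yl]oct-5-en-1-yn-1-yl}silane, via homopropargylzinc bromide 15 (not isolated)
Conditions: 14, Zn dust (BrCH2CH2Br/Me3SiCl activation), LiCl, THF, 50 °C; then 13, Pd(PPh3)4 (5 mol %), THF, rt
Reagents that add atoms: zinc, [Zn] (stays only in 15)
Why: Negishi cross-coupling of the primary alkylzinc with the alkenyl iodide proceeds with retention of the (E) geometry and forms C5–C6.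

Step 11
Reactants: 16 trimethyl{(5E)-6-methyl-8-[(1S)-2,6,6-trimethylcyclohex-2-en-1-yl]oct-5-en-1-yn-1-yl}silane
Product: 17 (6S)-1,5,5-trimethyl-6-[(3E)-3-methyloct-3-en-7-yn-1-yl]cyclohex-1-ene
Conditions: K2CO3, MeOH, rt
Reagents that add atoms: none
Why: Methoxide-mediated protodesilylation of the alkynylsilane frees the terminal alkyne without affecting the alkenes.

Step 12
Reactants: 17 (6S)-1,5,5-trimethyl-6-[(3E)-3-methyloct-3-en-7-yn-1-yl]cyclohex-1-ene
Product: 20 (2E,6E)-3,7-dimethyl-9-[(1S)-2,6,6-trimethylcyclohex-2-en-1-yl]nona-2,6-dien-1-ol, via dienyldimethylalane 18 (not isolated), via lithium butyldimethylalkenylaluminate 19 (not isolated)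
Conditions: Me3Al, Cp2ZrCl2 (0.25 equiv), CH2Cl2, rt; solvent exchange to THF/hexane; n-BuLi, −78 to 0 °C; (CH2O)n, rt
Reagents that add atoms: trimethylaluminium, C[Al](C)C; paraformaldehyde (as formaldehyde), C=O; n-butyllithium, [Li]CCCC (butyl and lithium stay only in 19)
Why: Negishi carboalumination again sets the trisubstituted (E)-alkene by syn methylalumination, and the more nucleophilic aluminate adds to formaldehyde with retention to give the (2E)-allylic alcohol.

Step 13
Reactants: 20 (2E,6E)-3,7-dimethyl-9-[(1S)-2,6,6-trimethylcyclohex-2-en-1-yl]nona-2,6-dien-1-ol; 21 arachidonic acid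
Product: 22 (2E,6E)-3,7-dimethyl-9-[(1S)-2,6,6-trimethylcyclohex-2-en-1-yl]nona-2,6-dien-1-yl (5Z,8Z,11Z,14Z)-icosa-5,8,11,14-tetraenoate (CNP0207506.1)
Conditions: DCC, DMAP (cat.), CH2Cl2, 0 °C to rt, argon, dark
Reagents that add atoms: none
Why: Steglich esterification acylates the primary allylic alcohol through the O-acylisourea and acylpyridinium under neutral conditions that should leave the skipped (Z)-tetraene, both (E)-alkenes and C1' unchanged.

**Compound list**

1 | 2,2-dimethylpent-4-enal | C=CCC(C)(C)C=O | starting material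
2 | triethyl phosphonoacetate | CCOC(=O)CP(=O)(OCC)OCC | starting material
3 | ethyl (2E)-4,4-dimethylhepta-2,6-dienoate | CCOC(=O)/C=C/C(C)(C)CC=C | intermediate
4 | ethyl (2E)-7-(9-borabicyclo[3.3.1]nonan-9-yl)-4,4-dimethylhept-2-enoate | CCOC(=O)/C=C/C(C)(C)CCCB1C2CCCC1CCC2 | intermediate
5 | ethyl (2E)-7-hydroxy-4,4-dimethylhept-2-enoate | CCOC(=O)/C=C/C(C)(C)CCCO | intermediate
6 | ethyl (2E)-4,4-dimethyl-7-oxohept-2-enoate | CCOC(=O)/C=C/C(C)(C)CCC=O | intermediate
7 | ethyl (2E,7Z)-8-iodo-4,4-dimethylnona-2,7-dienoate | CCOC(=O)/C=C/C(C)(C)CC/C=C(/C)I | intermediate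
8 | ethyl 2-[(1S)-2,6,6-trimethylcyclohex-2-en-1-yl]acetate | CCOC(=O)C[C@@H]1C(C)=CCCC1(C)C | intermediate
9 | 2-[(1S)-2,6,6-trimethylcyclohex-2-en-1-yl]ethan-1-ol | OCC[C@@H]1C(C)=CCCC1(C)C | intermediate
10 | (6S)-6-(2-iodoethyl)-1,5,5-trimethylcyclohex-1-ene | ICC[C@@H]1C(C)=CCCC1(C)C | intermediate
11 | (6S)-6-(but-3-yn-1-yl)-1,5,5-trimethylcyclohex-1-ene | C#CCC[C@@H]1C(C)=CCCC1(C)C | intermediate
12 | dimethyl{(1E)-2-methyl-4-[(1S)-2,6,6-trimethylcyclohex-2-en-1-yl]but-1-en-1-yl}alumane | C[Al](C)/C=C(\C)CC[C@@H]1C(C)=CCCC1(C)C | intermediate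
13 | (6S)-6-[(3E)-4-iodo-3-methylbut-3-en-1-yl]-1,5,5-trimethylcyclohex-1-ene | I/C=C(\C)CC[C@@H]1C(C)=CCCC1(C)C | intermediate
14 | (4-bromobut-1-yn-1-yl)trimethylsilane | C[Si](C)(C)C#CCCBr | starting material
15 | bromo[4-(trimethylsilyl)but-3-yn-1-yl]zinc | C[Si](C)(C)C#CCC[Zn]Br | intermediate
16 | trimethyl{(5E)-6-methyl-8-[(1S)-2,6,6-trimethylcyclohex-2-en-1-yl]oct-5-en-1-yn-1-yl}silane | C[Si](C)(C)C#CCC/C=C(\C)CC[C@@H]1C(C)=CCCC1(C)C | intermediate
17 | (6S)-1,5,5-trimethyl-6-[(3E)-3-methyloct-3-en-7-yn-1-yl]cyclohex-1-ene | C#CCC/C=C(\C)CC[C@@H]1C(C)=CCCC1(C)C | intermediate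
18 | {(1E,5E)-2,6-dimethyl-8-[(1S)-2,6,6-trimethylcyclohex-2-en-1-yl]octa-1,5-dien-1-yl}dimethylalumane | C[Al](C)/C=C(\C)CC/C=C(\C)CC[C@@H]1C(C)=CCCC1(C)C | intermediate
19 | lithium butyl{(1E,5E)-2,6-dimethyl-8-[(1S)-2,6,6-trimethylcyclohex-2-en-1-yl]octa-1,5-dien-1-yl}dimethylaluminate | [Li+].CCCC[Al-](C)(C)/C=C(\C)CC/C=C(\C)CC[C@@H]1C(C)=CCCC1(C)C | intermediate
20 | (2E,6E)-3,7-dimethyl-9-[(1S)-2,6,6-trimethylcyclohex-2-en-1-yl]nona-2,6-dien-1-ol | OC/C=C(\C)CC/C=C(\C)CC[C@@H]1C(C)=CCCC1(C)C | intermediate
21 | arachidonic acid, (5Z,8Z,11Z,14Z)-icosa-5,8,11,14-tetraenoic acid | CCCCC/C=C\C/C=C\C/C=C\C/C=C\CCCC(=O)O | starting material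
22 | (2E,6E)-3,7-dimethyl-9-[(1S)-2,6,6-trimethylcyclohex-2-en-1-yl]nona-2,6-dien-1-yl (5Z,8Z,11Z,14Z)-icosa-5,8,11,14-tetraenoate | CCCCC/C=C\C/C=C\C/C=C\C/C=C\CCCC(=O)OC/C=C(\C)CC/C=C(\C)CC[C@@H]1C(C)=CCCC1(C)C | target

**Step count**

Total: 13 steps. Longest linear sequence: 13 steps (1 to 22); 2, 14 and 21 enter as purchased materials.

**Steps most likely to fail**

Step 5 (proposed new method). The bisphosphine may discriminate the enoate faces poorly. The palladium enolate may undergo β-hydride elimination to the alkylidene ester, or formate may reduce the alkenylpalladium before it cyclises onto the hindered neopentyl β-carbon. The fallback sets out from 7 and closes the same C1'–C2' bond by a known tin hydride-mediated alkenyl radical cyclisation onto the enoate (Bu3SnH, AIBN, benzene, 80 °C; 6-exo-trig). This should give racemic ethyl 2-(2,6,6-trimethylcyclohex-2-en-1-yl)acetate F1. The enantiomers are then separated by preparative chromatography on a chiral stationary phase (cellulose tris(3,5-dimethylphenylcarbamate)); the (S)-enantiomer is compound 8, where the route is rejoined.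

Step 4. The α-iodo ylide may form incompletely or decompose, and the (Z) geometry may erode during olefination. The fallback sets out from aldehyde 6. Ramirez dibromo-olefination (CBr4, PPh3, CH2Cl2, 0 °C) should give ethyl (2E)-8,8-dibromo-4,4-dimethylocta-2,7-dienoate F2. Palladium-catalysed trans-selective monomethylation of the bromine trans to the chain (MeZnCl, PdCl2(DPEphos) cat., THF, 0 °C to rt) should then give ethyl (2E,7Z)-8-bromo-4,4-dimethylnona-2,7-dienoate F3. F3 carries its halogen cis to the chain as 7 does and is cyclised under the conditions of step 5 in place of 7, rejoining the route at 8.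

Step 2. The borane may also attack the enoate (conjugate reduction or hydroboration), and the hydroxy enoate may close to a tetrahydropyran by oxa-Michael addition during the basic oxidation. The fallback changes the order of events so that the enoate is introduced last; it sets out from 1 and rejoins the route at 7.
- Acetalisation (HC(OMe)3, p-TsOH cat., MeOH) gives 5,5-dimethoxy-4,4-dimethylpent-1-ene F4.
- Hydroboration–oxidation (9-BBN, THF; NaOH, H2O2) gives 5,5-dimethoxy-4,4-dimethylpentan-1-ol F5.
- Dess–Martin oxidation gives 5,5-dimethoxy-4,4-dimethylpentanal F6.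
- Iodo-olefination as in step 4 gives (2Z)-2-iodo-7,7-dimethoxy-6,6-dimethylhept-2-ene F7.
- Acetal hydrolysis (aqueous oxalic acid, THF) gives (5Z)-6-iodo-2,2-dimethylhept-5-enal F8.
- Horner–Wadsworth–Emmons olefination of F8 with 2 (NaH, THF) gives 7.

**Further compounds**

F1 | step 5 | racemic ethyl 2-(2,6,6-trimethylcyclohex-2-en-1-yl)acetate | CCOC(=O)CC1C(C)=CCCC1(C)C
F2 | step 4 | ethyl (2E)-8,8-dibromo-4,4-dimethylocta-2,7-dienoate | CCOC(=O)/C=C/C(C)(C)CCC=C(Br)Br
F3 | step 4 | ethyl (2E,7Z)-8-bromo-4,4-dimethylnona-2,7-dienoate | CCOC(=O)/C=C/C(C)(C)CC/C=C(/C)Br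
F4 | step 2 | 5,5-dimethoxy-4,4-dimethylpent-1-ene | C=CCC(C)(C)C(OC)OC
F5 | step 2 | 5,5-dimethoxy-4,4-dimethylpentan-1-ol | OCCCC(C)(C)C(OC)OC
F6 | step 2 | 5,5-dimethoxy-4,4-dimethylpentanal | O=CCCC(C)(C)C(OC)OC
F7 | step 2 | (2Z)-2-iodo-7,7-dimethoxy-6,6-dimethylhept-2-ene | C/C(I)=C/CCC(C)(C)C(OC)OC
F8 | step 2 | (5Z)-6-iodo-2,2-dimethylhept-5-enal | O=CC(C)(C)CC/C=C(/C)I
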